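## The problem

Compound 14, 2-(3,5-dihydroxy-4-methoxyphenyl)-3,5-dihydroxy-7,8-dimethoxy-4H-chromen-4-one, is a flat, achiral flavonol: benzene ring A fused to 4-pyranone ring C, with aryl ring B on C2. No stereocentre has to be set; the only one that appears on the way (C2 of keto ester 12) is racemic and becomes the sp2 carbon C3. The real task is oxygen bookkeeping. Seven oxygens (C3, C5, C7, C8, C3', C4', C5') must end as four hydroxyls and three methyl ethers, and apart from the chelated C5 position no late methylation or demethylation can be relied on to tell them apart. The pattern therefore has to come in with the building blocks, and the four hydroxyls should share one removable mask. Ring A is the awkward half: a 5-hydroxy-7,8-dioxygenated chromone can drift into the 5,6,7 series by opening and reclosure of ring C in hot strong acid (Wessely–Moser), so ring C must be closed with only one possible regiochemistry and no strongly acidic step may follow. The free compound combines a 3-hydroxy-4-pyranone, a peri-hydroxy ketone and an electron-rich dihydroxyanisole, all air-sensitive as phenolates, and its three aryl methyl ethers rule out BBr3-type reagents; the hydroxyls should be freed last, under neutral conditions. The feature that permits a direct annulation is in ring A: C8a, which carries O1, has C8 (methoxylated) on one side and C4a (unsubstituted) on the other, and C4a is also ortho to the C5 oxygen and para to the C7 methoxyl. A phenol holding the ring A oxygens can therefore accept the C2–C3–C4 unit in one way only, by acylation at C4a and condensation at the C8a oxygen.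

## Retrosynthesis

**14 to 13.** The four O–H bonds at C3, C5, C3' and C5' are traced back to four benzyl ethers in 13, removed together by hydrogenolysis. Benzyl is preferred to an acyl group at the C3 oxygen, even though an α-acyloxy keto ester would be easy to make. An ester at that position would be exposed to acyl transfer to the phenol during the hot annulation and would need its own cleavage step, whereas an ether is inert to heat and leaves with the other three. The forward step must only spare the C2=C3 bond and the methyl ethers.

**13 to 6 and 12.** Ring C is cut at C4–C4a and O1–C2, giving phenol 6 (ring A with all its oxygens) and the 2-benzyloxy-3-oxo ester 12 (C2, C3, C4 and ring B). This is preferred to its neighbours for two reasons: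
- Oxidative closure of a 2'-hydroxychalcone (Algar–Flynn–Oyamada) is known to turn to aurones when the chalcone carries a 6'-substituent, which the C5 oxygen would be.
- An acyl-transfer route of the Baker–Venkataraman kind needs a ring A ω-oxygenated acetophenone first. That is the same ortho-acylation problem without a ring closure to pull it forward.

The cut divides 13 into two halves of similar size, each four steps from a commercial arene. The forward reaction must acylate carbon ortho to the hydroxyl rather than stop at oxygen or go para, give the chromone and not the coumarin, and leave four benzyl ethers intact at about 240 °C.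

**12 to 10 and 11.** The bond between the α-carbon and the aroyl carbon is cut, giving aroyl chloride 10 and ethyl 2-(benzyloxy)acetate 11, joined by a crossed Claisen acylation. This brings the C3 oxygen in already benzylated. The alternative of building the unsubstituted aroylacetate and oxidising its α-position afterwards costs at least one more step. The forward step needs C-acylation of an ester enolate without over-addition to the new ketone.

**10 to 9, 8 and 7.** Acid chloride 10 comes from acid 9, which comes from benzyl ester 8 by saponification, and 8 from commercial 3,5-dihydroxy-4-methoxybenzoic acid 7 by exhaustive benzylation. Only O–C and C–Cl bonds are involved; the ring B pattern, with its central methyl ether, is bought ready-made.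

**6 to 5, 4, 3, 2 and 1.** Phenol 6 has its free hydroxyl next to a methoxyl and a benzyloxy group meta to it. The two oxygens are told apart by a temporary silyl ether: 6 comes from silyl ether 5, 5 from phenol 4 by benzylation, and 4 from arylboronate 3 by oxidation of the C–B bond. The C–B bond is cut back to a C–H bond of silyl ether 2, made from commercial 2,3-dimethoxyphenol 1. The position concerned is meta to all three oxygens of 2 and cannot be reached by electrophilic substitution. Sterically controlled C–H borylation is asked to pick the one ring hydrogen that has no ortho substituent.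

## Roads not taken

**Alternative 1: Moore cyclobutenone ring expansion, ring A built last.** The cut is at C4a–C5, through ring A. Heating racemic 4-{5-(benzyloxy)-6-[3,5-bis(benzyloxy)-4-methoxyphenyl]-4-oxo-4H-pyran-2-yl}-3,4-dimethoxycyclobut-2-en-1-one A1 would open the four-membered ring to a dienylketene. Its ketene carbon would bond to the pyranone CH carbon and, after tautomerisation, give 3-(benzyloxy)-2-[3,5-bis(benzyloxy)-4-methoxyphenyl]-5-hydroxy-7,8-dimethoxy-4H-chromen-4-one A2.
- Merits: the ring A pattern is fixed by the cyclobutenone, so there is no ortho/para question. The 5-hydroxyl arrives free, and the thermolysis runs well below the temperature of the chosen annulation. In regiochemical certainty and mildness it is the better key step.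
- Weak points: A1 is hard to assemble. It needs a fully substituted 4-pyranone metalated at its one free α-position (pyranones tend to ring-open with strong bases and nucleophiles), regioselective addition to a squarate-type dione, and O-methylation of a hindered tertiary alkoxide. A pyranone double bond as the 2π partner of the electrocyclisation is less established than an arene or a simple alkene.
- Comparison: the chosen plan has a rougher key step but reaches it in four simple steps per half from cheap aromatic compounds.

**Alternative 2: aurone epoxide ring expansion.** The cut is at O1–C2. Acid would open the benzylic C–O bond of racemic 3'-[3,5-bis(benzyloxy)-4-methoxyphenyl]-4,6,7-trimethoxy-3H-spiro[1-benzofuran-2,2'-oxiran]-3-one A3, and migration of the ring oxygen from the spiro carbon to the benzylic carbon would give 2-[3,5-bis(benzyloxy)-4-methoxyphenyl]-3-hydroxy-5,7,8-trimethoxy-4H-chromen-4-one A4.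
- Merits: it uses the aurone pathway that 6'-substituted chalcones prefer anyway, delivers the 3-hydroxyl directly, and the key step is run cold.
- Weak points: the rearrangement depends on a benzylic cation, and ring B stabilises it poorly. Its 4-methoxyl is twisted out of conjugation by two ortho benzyloxy groups, and these sit meta to the cationic centre. Opening at the spiro carbon, acyl shifts and simple hydrolysis are then likely competitors. A4 also carries a 5-methyl ether that must be removed selectively afterwards with a chelating Lewis acid, and A3 itself needs a benzofuranone synthesis, a condensation and an epoxidation.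
- Comparison: the chosen plan brings the C5 oxygen in already differentiated and needs no cation on ring B.

**Alternative 3: ring C closed by O-arylation at C8a.** The cut is at O1–C8a. The enolate oxygen of 2-(benzyloxy)-1-[6-(benzyloxy)-2-fluoro-3,4-dimethoxyphenyl]-3-[3,5-bis(benzyloxy)-4-methoxyphenyl]propane-1,3-dione A5 would displace the ortho fluoride to give 3,5-bis(benzyloxy)-2-[3,5-bis(benzyloxy)-4-methoxyphenyl]-7,8-dimethoxy-4H-chromen-4-one A6, which is the same compound as 13.
- Merits: carbonate base at moderate temperature, no ring A regiochemistry to decide, and the same one-step end game. As a ring closure it is milder and more predictable than a melt at 240 °C.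
- Weak points: the fluoride sits on a ring with three alkoxy donors and is activated only by the ortho carbonyl, with a methoxyl beside it, so the substitution is expected to be slow. The fluorinated, fully substituted ring A acyl unit is not commercial and would cost several steps with its own regiochemical problems. A5 then needs a further acylation to assemble.
- Comparison: the chosen plan replaces this with a phenol made in four steps, whose hydroxyl provides both the nucleophile and the regiocontrol.

Key step: step 9

Remark on the chemistry: compounds 1, 7 and 11 are taken to be commercially available; 12 is handled as the racemate (partly enolised), which does not matter because its C2 becomes the sp2 carbon C3 of 13.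

## Route

Step 1
Reactants: 1 2,3-dimethoxyphenol
Product: 2 (2,3-dimethoxyphenoxy)tri(propan-2-yl)silane
Conditions: iPr3SiCl, imidazole, DMF, rt
Reagents that add atoms: chlorotri(propan-2-yl)silane, CC(C)[Si](Cl)(C(C)C)C(C)C
Why: Standard imidazole-promoted silylation of a phenol. The bulky silyl ether masks the oxygen that must be free in step 9, survives the carbonate base of step 3 and shields the neighbouring C6–H from the borylation catalyst.

Step 2
Reactants: 2 (2,3-dimethoxyphenoxy)tri(propan-2-yl)silane
Product: 4 3,4-dimethoxy-5-{[tri(propan-2-yl)silyl]oxy}phenol, via aryl pinacol boronate 3 (not isolated)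
Conditions: B2pin2, [Ir(OMe)(cod)]2 (cat.), 4,4'-di-tert-butyl-2,2'-bipyridine (cat.), THF, 80 °C; then aq. KHSO5 (Oxone), acetone, rt
Reagents that add atoms: bis(pinacolato)diboron, CC1(C)OB(OC1(C)C)B1OC(C)(C)C(C)(C)O1 (boryl group of 3); potassium peroxymonosulfate, [K+].OOS(=O)(=O)[O-] (new phenolic oxygen of 4)
Why: Iridium-catalysed aromatic C–H borylation is sterically governed: H4 lies next to a methoxyl and H6 next to the silyl ether, so only C5, which has no ortho substituent, is borylated. Oxidation of the C–B bond by peroxymonosulfate (aryl shift from boron to oxygen, then hydrolysis) in the same flask gives the phenol at a position that electrophilic substitution cannot reach.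

Step 3
Reactants: 4 3,4-dimethoxy-5-{[tri(propan-2-yl)silyl]oxy}phenol
Product: 5 [5-(benzyloxy)-2,3-dimethoxyphenoxy]tri(propan-2-yl)silane
Conditions: BnBr, K2CO3, acetone, reflux
Reagents that add atoms: benzyl bromide, BrCc1ccccc1
Why: Williamson etherification of the only free phenol; an aryl triisopropylsilyl ether is stable to K2CO3 in acetone.

Step 4
Reactants: 5 [5-(benzyloxy)-2,3-dimethoxyphenoxy]tri(propan-2-yl)silane
Product: 6 5-(benzyloxy)-2,3-dimethoxyphenol
Conditions: Bu4NF, THF, 0 °C; aq. NH4Cl
Reagents that add atoms: none
Why: Fluoride-induced cleavage of the aryl silyl ether, driven by Si–F bond formation; benzyl and methyl ethers are untouched, so the hydroxyl next to the methoxyl is the only free one.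

Step 5
Reactants: 7 3,5-dihydroxy-4-methoxybenzoic acid
Product: 8 benzyl 3,5-bis(benzyloxy)-4-methoxybenzoate
Conditions: BnBr (3.5 equiv), K2CO3, DMF, 60 °C
Reagents that add atoms: benzyl bromide, BrCc1ccccc1
Why: Exhaustive O-alkylation of the two phenols (Williamson ether synthesis) and of the carboxylate with benzyl bromide.

Step 6
Reactants: 8 benzyl 3,5-bis(benzyloxy)-4-methoxybenzoate
Product: 9 3,5-bis(benzyloxy)-4-methoxybenzoic acid
Conditions: NaOH, THF/MeOH/H2O, 60 °C; then aq. HCl
Reagents that add atoms: sodium hydroxide, [Na+].[OH-]
Why: Saponification of the benzyl ester; aryl benzyl ethers are inert to hydroxide.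

Step 7
Reactants: 9 3,5-bis(benzyloxy)-4-methoxybenzoic acid
Product: 10 3,5-bis(benzyloxy)-4-methoxybenzoyl chloride
Conditions: (COCl)2, DMF (cat.), CH2Cl2, 0 °C to rt
Reagents that add atoms: oxalyl chloride, O=C(Cl)C(=O)Cl
Why: Acid chloride formation through the chloroiminium species from oxalyl chloride and DMF; the by-products are gases and the crude chloride is used directly.

Step 8
Reactants: 10 3,5-bis(benzyloxy)-4-methoxybenzoyl chloride; 11 ethyl 2-(benzyloxy)acetate
Product: 12 ethyl 2-(benzyloxy)-3-[3,5-bis(benzyloxy)-4-methoxyphenyl]-3-oxopropanoate (racemic)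
Conditions: 11 (2.1 equiv), LiN(SiMe3)2 (2.2 equiv), THF, −78 °C; then 10, −78 to −40 °C; aq. NH4Cl
Reagents that add atoms: none
Why: Crossed Claisen condensation: the lithium enolate of the alkoxyacetate is C-acylated by the aroyl chloride, and the second equivalent of enolate deprotonates the more acidic keto ester as it forms, which protects the ketone from a second addition. The new stereocentre is not controlled (racemic, partly enolised) and is lost in step 9.

Step 9
Reactants: 6 5-(benzyloxy)-2,3-dimethoxyphenol; 12 ethyl 2-(benzyloxy)-3-[3,5-bis(benzyloxy)-4-methoxyphenyl]-3-oxopropanoate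
Product: 13 3,5-bis(benzyloxy)-2-[3,5-bis(benzyloxy)-4-methoxyphenyl]-7,8-dimethoxy-4H-chromen-4-one
Conditions: 6 (1.0 equiv), 12 (1.5 equiv), Ph2O, 240–250 °C, N2 sweep (EtOH and H2O distilled out)
Reagents that add atoms: none
Why: This is the Mentzer thermal chromone synthesis (the acid-free relative of the Simonis reaction), here with a 3-oxo ester that carries an ether substituent at C2. Above about 200 °C keto ester 12 loses ethanol to an α-benzyloxy aroylketene, which phenol 6 captures either at oxygen (aryl keto ester, which re-forms the ketene on further heating) or, with hydrogen-bonded delivery from the hydroxyl, at the ortho carbon C6. The ortho C-acyl product is a 2-hydroxyaryl 2-benzyloxy-1,3-diketone, which holds the new C4–C4a bond; its phenolic oxygen then adds to the aryl ketone carbonyl in a 6-exo-trig closure, and loss of water gives the aromatic pyranone ring C with the O1–C2 bond. Chromone rather than coumarin is expected because without acid the ketone carbonyl is not activated for a Pechmann-type attack on the arene, whereas the ketene carbon is a strong acylating agent. Site selectivity rests on the substrate: C6 of 6 is the only carbon ortho to the hydroxyl (C2 carries a methoxyl), it is activated by the ortho hydroxyl, the ortho benzyloxy and the para methoxy group, and only acylation there can be drained irreversibly by cyclodehydration. No stereocentre is formed; the racemic centre of 12 becomes the sp2 carbon C3. The four benzyl ethers are expected to tolerate the short heating, and an ether rather than an ester on the C3 oxygen excludes acyl transfer to the phenol.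

Step 10
Reactants: 13 3,5-bis(benzyloxy)-2-[3,5-bis(benzyloxy)-4-methoxyphenyl]-7,8-dimethoxy-4H-chromen-4-one
Product: 14 2-(3,5-dihydroxy-4-methoxyphenyl)-3,5-dihydroxy-7,8-dimethoxy-4H-chromen-4-one
Conditions: H2 (1 atm), 10% Pd/C, THF/MeOH, rt
Reagents that add atoms: none
Why: Catalytic hydrogenolysis of four benzyl ethers (three aryl ethers and the enol-type ether at C3) under neutral conditions. The tetrasubstituted, conjugated C2=C3 bond and the methyl ethers should not be affected at 1 atm, and the oxidation-prone polyphenol is released without base.

## Compound list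

1 | 2,3-dimethoxyphenol | COc1cccc(O)c1OC | starting material
2 | (2,3-dimethoxyphenoxy)tri(propan-2-yl)silane | COc1cccc(O[Si](C(C)C)(C(C)C)C(C)C)c1OC | intermediate
3 | [2,3-dimethoxy-5-(4,4,5,5-tetramethyl-1,3,2-dioxaborolan-2-yl)phenoxy]tri(propan-2-yl)silane | COc1cc(B2OC(C)(C)C(C)(C)O2)cc(O[Si](C(C)C)(C(C)C)C(C)C)c1OC | intermediate (not isolated)
4 | 3,4-dimethoxy-5-{[tri(propan-2-yl)silyl]oxy}phenol | COc1cc(O)cc(O[Si](C(C)C)(C(C)C)C(C)C)c1OC | intermediate
5 | [5-(benzyloxy)-2,3-dimethoxyphenoxy]tri(propan-2-yl)silane | COc1cc(OCc2ccccc2)cc(O[Si](C(C)C)(C(C)C)C(C)C)c1OC | intermediate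
6 | 5-(benzyloxy)-2,3-dimethoxyphenol | COc1cc(OCc2ccccc2)cc(O)c1OC | intermediate
7 | 3,5-dihydroxy-4-methoxybenzoic acid | COc1c(O)cc(cc1O)C(=O)O | starting material
8 | benzyl 3,5-bis(benzyloxy)-4-methoxybenzoate | COc1c(OCc2ccccc2)cc(cc1OCc1ccccc1)C(=O)OCc1ccccc1 | intermediate
9 | 3,5-bis(benzyloxy)-4-methoxybenzoic acid | COc1c(OCc2ccccc2)cc(cc1OCc1ccccc1)C(=O)O | intermediate
10 | 3,5-bis(benzyloxy)-4-methoxybenzoyl chloride | COc1c(OCc2ccccc2)cc(cc1OCc1ccccc1)C(=O)Cl | intermediate
11 | ethyl 2-(benzyloxy)acetate | CCOC(=O)COCc1ccccc1 | starting material
12 | ethyl 2-(benzyloxy)-3-[3,5-bis(benzyloxy)-4-methoxyphenyl]-3-oxopropanoate (racemic) | CCOC(=O)C(OCc1ccccc1)C(=O)c1cc(OCc2ccccc2)c(OC)c(OCc2ccccc2)c1 | intermediate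
13 | 3,5-bis(benzyloxy)-2-[3,5-bis(benzyloxy)-4-methoxyphenyl]-7,8-dimethoxy-4H-chromen-4-one | COc1cc(OCc2ccccc2)c2c(=O)c(OCc3ccccc3)c(-c3cc(OCc4ccccc4)c(OC)c(OCc4ccccc4)c3)oc2c1OC | intermediate
14 | 2-(3,5-dihydroxy-4-methoxyphenyl)-3,5-dihydroxy-7,8-dimethoxy-4H-chromen-4-one | COc1cc(O)c2c(=O)c(O)c(-c3cc(O)c(OC)c(O)c3)oc2c1OC | target

## Step count and least certain steps

Total: 10 steps. Longest linear sequence: 6 steps (steps 1–4, 9, 10; the other arm, steps 5–8, 9, 10, is equally long).

**Step 9 (key step).** The most likely failure is that the ketene is captured only at the phenol oxygen and the acyl group does not move on to carbon. The next is acylation at C4 of 6, para to the hydroxyl, which is activated to a similar degree and cannot cyclise. Slow thermal loss of benzyl groups over a long heating time is a further risk. The fallback sets out from 6 and 12 and returns at 13; it makes the same two bonds one at a time with an ortho-specific first step.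
- Keto ester 12 is dealkoxycarbonylated (LiCl, wet DMSO, 150 °C; Krapcho reaction) to 2-(benzyloxy)-1-[3,5-bis(benzyloxy)-4-methoxyphenyl]ethan-1-one F1.
- Phenol 6 is formylated with MgCl2, Et3N and paraformaldehyde in MeCN, which delivers the formyl group only ortho to the hydroxyl, to give 6-(benzyloxy)-2-hydroxy-3,4-dimethoxybenzaldehyde F2.
- Aldol addition of the lithium enolate of F1 (LiN(SiMe3)2, THF, −78 °C) to the lithium phenoxide of F2 gives 2-(benzyloxy)-3-[6-(benzyloxy)-2-hydroxy-3,4-dimethoxyphenyl]-1-[3,5-bis(benzyloxy)-4-methoxyphenyl]-3-hydroxypropan-1-one F3 as a mixture of diastereomers.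
- Oxidation of its benzylic alcohol with MnO2 gives 2-(benzyloxy)-1-[6-(benzyloxy)-2-hydroxy-3,4-dimethoxyphenyl]-3-[3,5-bis(benzyloxy)-4-methoxyphenyl]propane-1,3-dione F4. This is the diketone that the thermal reaction passes through, and it is cyclodehydrated with catalytic TsOH in warm toluene to 13.

**Step 8.** The electron-rich aroyl chloride is a sluggish electrophile at low temperature, so self-condensation of the ester enolate and O-acylation of the product enolate may consume material. The fallback sets out from 10 and returns at 12. Decarboxylative acylation of EtO2CCH2CO2K (potassium ethyl malonate) with 10 in the presence of MgCl2 and Et3N in MeCN gives ethyl 3-[3,5-bis(benzyloxy)-4-methoxyphenyl]-3-oxopropanoate F5. Diazo transfer with 4-acetamidobenzenesulfonyl azide and Et3N gives ethyl 3-[3,5-bis(benzyloxy)-4-methoxyphenyl]-2-diazo-3-oxopropanoate F6. Rh2(OAc)4-catalysed O–H insertion of the derived carbenoid into benzyl alcohol then gives 12.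

**Step 10.** Hydrogenolysis may stall, because partly debenzylated intermediates are poorly soluble and the chelating polyphenol can slow the catalyst, or forcing it may begin to saturate the C2=C3 bond. The fallback sets out from 13 and returns at 14 with no new intermediate: Lewis-acid debenzylation with BCl3 and pentamethylbenzene as cation scavenger in CH2Cl2 at −78 °C, which removes aryl and enol benzyl ethers and should leave the methyl ethers at that temperature.

**Step 3.** Under carbonate base the phenoxide of 4 could take up the silyl group of another molecule, which would scramble the oxygen that gets benzylated. The fallback sets out from 4 and returns at 5 with no new intermediate: Mitsunobu etherification with benzyl alcohol, PPh3 and diisopropyl azodicarboxylate in THF, which never generates a free phenoxide.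

## Further compounds

F1 | step 9 | 2-(benzyloxy)-1-[3,5-bis(benzyloxy)-4-methoxyphenyl]ethan-1-one | COc1c(OCc2ccccc2)cc(cc1OCc1ccccc1)C(=O)COCc1ccccc1
F2 | step 9 | 6-(benzyloxy)-2-hydroxy-3,4-dimethoxybenzaldehyde | COc1cc(OCc2ccccc2)c(C=O)c(O)c1OC
F3 | step 9 | 2-(benzyloxy)-3-[6-(benzyloxy)-2-hydroxy-3,4-dimethoxyphenyl]-1-[3,5-bis(benzyloxy)-4-methoxyphenyl]-3-hydroxypropan-1-one (mixture of racemic diastereomers) | COc1cc(OCc2ccccc2)c(C(O)C(OCc2ccccc2)C(=O)c2cc(OCc3ccccc3)c(OC)c(OCc3ccccc3)c2)c(O)c1OC
F4 | step 9 | 2-(benzyloxy)-1-[6-(benzyloxy)-2-hydroxy-3,4-dimethoxyphenyl]-3-[3,5-bis(benzyloxy)-4-methoxyphenyl]propane-1,3-dione (racemic) | COc1cc(OCc2ccccc2)c(C(=O)C(OCc2ccccc2)C(=O)c2cc(OCc3ccccc3)c(OC)c(OCc3ccccc3)c2)c(O)c1OC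
F5 | step 8 | ethyl 3-[3,5-bis(benzyloxy)-4-methoxyphenyl]-3-oxopropanoate | CCOC(=O)CC(=O)c1cc(OCc2ccccc2)c(OC)c(OCc2ccccc2)c1
F6 | step 8 | ethyl 3-[3,5-bis(benzyloxy)-4-methoxyphenyl]-2-diazo-3-oxopropanoate | CCOC(=O)C(=[N+]=[N-])C(=O)c1cc(OCc2ccccc2)c(OC)c(OCc2ccccc2)c1
F0 | step 10 | none | none
F0 | step 3 | none | none
A1 | alternative 1 | 4-{5-(benzyloxy)-6-[3,5-bis(benzyloxy)-4-methoxyphenyl]-4-oxo-4H-pyran-2-yl}-3,4-dimethoxycyclobut-2-en-1-one (racemic) | COC1=CC(=O)C1(OC)c1cc(=O)c(OCc2ccccc2)c(-c2cc(OCc3ccccc3)c(OC)c(OCc3ccccc3)c2)o1
A2 | alternative 1 | 3-(benzyloxy)-2-[3,5-bis(benzyloxy)-4-methoxyphenyl]-5-hydroxy-7,8-dimethoxy-4H-chromen-4-one | COc1cc(O)c2c(=O)c(OCc3ccccc3)c(-c3cc(OCc4ccccc4)c(OC)c(OCc4ccccc4)c3)oc2c1OC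
A3 | alternative 2 | 3'-[3,5-bis(benzyloxy)-4-methoxyphenyl]-4,6,7-trimethoxy-3H-spiro[1-benzofuran-2,2'-oxiran]-3-one (racemic; aryl group cis to the ring oxygen, one enantiomer drawn) | COc1cc(OC)c2c(c1OC)O[C@@]1(C2=O)O[C@H]1c1cc(OCc2ccccc2)c(OC)c(OCc2ccccc2)c1
A4 | alternative 2 | 2-[3,5-bis(benzyloxy)-4-methoxyphenyl]-3-hydroxy-5,7,8-trimethoxy-4H-chromen-4-one | COc1cc(OC)c2c(=O)c(O)c(-c3cc(OCc4ccccc4)c(OC)c(OCc4ccccc4)c3)oc2c1OC
A5 | alternative 3 | 2-(benzyloxy)-1-[6-(benzyloxy)-2-fluoro-3,4-dimethoxyphenyl]-3-[3,5-bis(benzyloxy)-4-methoxyphenyl]propane-1,3-dione (racemic) | COc1cc(OCc2ccccc2)c(C(=O)C(OCc2ccccc2)C(=O)c2cc(OCc3ccccc3)c(OC)c(OCc3ccccc3)c2)c(F)c1OC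
A6 | alternative 3 | 3,5-bis(benzyloxy)-2-[3,5-bis(benzyloxy)-4-methoxyphenyl]-7,8-dimethoxy-4H-chromen-4-one | COc1cc(OCc2ccccc2)c2c(=O)c(OCc3ccccc3)c(-c3cc(OCc4ccccc4)c(OC)c(OCc4ccccc4)c3)oc2c1OC
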